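C1 is the ring stereocentre and carries C15(=C16H2)–C17–C18–C19=C20Me2; the 14-membered ring runs C1, C2, C3=C4(Me), C5, C6, C7=C8(CH2OH), C9, C10, C11=C12(Me), C13, C14. The strategy rests on the C5–C6 CH2–CH2 bond of this ring, which lies between the two ring-cis trisubstituted alkenes C3=C4 and C7=C8, so both carbons are primary allylic termini of like polarity; C5–C4(Me)=C3–C2–C1–C14 is the ring of (S)-carvone.
C5–C6 is made last by reductive coupling of an acyclic bis(allylic chloride) with activated zerovalent barium; this closes the only ring. The C8 oxygen is carried through this step as a lithium alkoxide, not as a silyl ether, because a C6-centred allylbarium would expel silanolate from C8–CH2OSi by 1,4-elimination.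
The acyclic chain comes from C13–C14: a C14 phenyl sulfone (carvone-derived C5–C1/C14 piece with the side chain) is alkylated by a C13 allylic bromide (C6–C13 piece), then desulfonylated.
Carvone piece: α′-hydroxylation, Pb(OAc)4 cleavage of the C1–C6 ring bond of carvone with immediate reduction (Z-enoate plus C14 alcohol), C14 sulfone, then C17–C18 by ene chlorination and prenyl sulfone alkylation. The prenylation is placed after ring opening because the enone of carvone would not survive a sulfonyl carbanion.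
C6–C13 piece: but-2-yne-1,4-diol; trans-hydroalumination/iodination fixes C7=C8, Negishi coupling adds C9–C13, SeO2 oxidation functionalises C13.

Key step: step 20

Assumption: atom labels C1–C20 are those of the first overview line; the carbinol carbon of the α′-hydroxy ketone and the sulfonyl-bearing carbons made in steps 7 and 15 form as epimer mixtures, which is harmless because each is erased again.

Step 1
Reactants: 1 (S)-(+)-carvone
Product: 3 (5R)-6-hydroxy-2-methyl-5-(prop-1-en-2-yl)cyclohex-2-en-1-one (C6 epimer mixture), via potassium dienolate 2 (not isolated)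
Conditions: KN(SiMe3)2, THF, −78 °C; then 3-phenyl-2-(phenylsulfonyl)oxaziridine, −78 °C; NH4Cl (aq)
Reagents that add atoms: 3-phenyl-2-(phenylsulfonyl)oxaziridine, O=S(=O)(c1ccccc1)N1OC1c1ccccc1
Why: Kinetic deprotonation at C6 (α′) gives the cross-conjugated dienolate, to which the N-sulfonyloxaziridine transfers oxygen (Davis enolate hydroxylation); the carvone stereocentre is untouched (its descriptor becomes R by priority only) and the new carbinol centre is erased in step 2.

Step 2
Reactants: 3 (5R)-6-hydroxy-2-methyl-5-(prop-1-en-2-yl)cyclohex-2-en-1-one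
Product: 5 methyl (2Z,5R)-5-(hydroxymethyl)-2,6-dimethylhepta-2,6-dienoate, via aldehyde ester 4 (not isolated)
Conditions: Pb(OAc)4, MeOH/PhH (1:1), 0 °C; filter (Celite); then NaBH4, MeOH, 0 °C
Reagents that add atoms: methanol, CO
Why: Pb(OAc)4 in methanol cleaves the α-ketol C1–C6 bond of the carvone ring (Criegee-type oxidative cleavage) to a methyl ester and an aldehyde, the ring-cis enone alkene becoming the Z-enoate C3=C4, and NaBH4 reduces the α-branched β,γ-unsaturated aldehyde at once, before it can epimerise or conjugate, without touching the enoate.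

Step 3
Reactants: 5 methyl (2Z,5R)-5-(hydroxymethyl)-2,6-dimethylhepta-2,6-dienoate
Product: 6 methyl (2Z,5R)-5-(iodomethyl)-2,6-dimethylhepta-2,6-dienoate
Conditions: I2, PPh3, imidazole, CH2Cl2, 0 → 25 °C
Reagents that add atoms: iodine, II
Why: Appel-type iodination of the primary C14 alcohol by SN2 on the alkoxyphosphonium ion; the neutral conditions leave the Z-enoate and the stereocentre alone.

Step 4
Reactants: 6 methyl (2Z,5R)-5-(iodomethyl)-2,6-dimethylhepta-2,6-dienoate
Product: 7 methyl (2Z,5R)-2,6-dimethyl-5-[(phenylsulfonyl)methyl]hepta-2,6-dienoate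
Conditions: PhSO2Na, Bu4NI (cat.), DMF, 50 °C
Reagents that add atoms: sodium benzenesulfinate, [Na+].[O-]S(=O)c1ccccc1
Why: SN2 displacement of the primary iodide by the sulfur of the sulfinate gives the C14 sulfone, the handle for the later C13–C14 bond.

Step 5
Reactants: 7 methyl (2Z,5R)-2,6-dimethyl-5-[(phenylsulfonyl)methyl]hepta-2,6-dienoate
Product: 8 methyl (2Z,5R)-6-(chloromethyl)-2-methyl-5-[(phenylsulfonyl)methyl]hepta-2,6-dienoate
Conditions: Ca(OCl)2, CO2 (solid), CH2Cl2/H2O, 0 °C
Reagents that add atoms: calcium hypochlorite, [Ca+2].[O-]Cl.[O-]Cl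
Why: Ene-type allylic chlorination with HOCl: Cl+ adds to the terminal CH2 of the electron-rich 1,1-disubstituted alkene and a methyl proton is lost, giving the 2-(chloromethyl)allyl unit (C17–Cl), while the electron-poor enoate alkene should not react.

Step 6
Reactants: 9 prenyl bromide
Product: 10 3-methylbut-2-en-1-yl phenyl sulfone
Conditions: PhSO2Na, DMF, 25 °C
Reagents that add atoms: sodium benzenesulfinate, [Na+].[O-]S(=O)c1ccccc1
Why: SN2 S-alkylation of benzenesulfinate by the primary allylic bromide.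

Step 7
Reactants: 8 methyl (2Z,5R)-6-(chloromethyl)-2-methyl-5-[(phenylsulfonyl)methyl]hepta-2,6-dienoate; 10 3-methylbut-2-en-1-yl phenyl sulfone
Product: 12 methyl (2Z,5R)-2,10-dimethyl-6-methylidene-8-(phenylsulfonyl)-5-[(phenylsulfonyl)methyl]undeca-2,9-dienoate (C8 epimers), via lithiated sulfone 11 (not isolated)
Conditions: 10, n-BuLi, THF, −78 °C; then 8, DMPU, −78 → −40 °C
Reagents that add atoms: none
Why: Alkylation of the sulfonyl-stabilised prenyl carbanion at its α-carbon by the 2-substituted allylic chloride (Julia-type sulfone alkylation) forms C17–C18; SN2 and SN2′ attack on this symmetrical allyl unit give the same product, and the far less acidic C14 sulfone is not deprotonated.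

Step 8
Reactants: 12 methyl (2Z,5R)-2,10-dimethyl-6-methylidene-8-(phenylsulfonyl)-5-[(phenylsulfonyl)methyl]undeca-2,9-dienoate
Product: 13 (2Z,5R)-2,10-dimethyl-6-methylidene-5-[(phenylsulfonyl)methyl]undeca-2,9-dien-1-ol
Conditions: PdCl2(dppp) (5 mol %), LiBHEt3 (6 equiv), THF, 0 → 25 °C
Reagents that add atoms: none
Why: Palladium-catalysed hydride substitution of the allylic sulfone (π-allylpalladium, hydride delivered to the less substituted terminus C18, which keeps C19=C20 in place) removes the auxiliary sulfonyl group, and the excess LiBHEt3 reduces the methyl ester to the Z-allylic alcohol; the non-allylic C14 sulfone is inert.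

Step 9
Reactants: 14 but-2-yne-1,4-diol
Product: 15 4-[(tert-butyldimethylsilyl)oxy]but-2-yn-1-ol
Conditions: NaH (1 equiv), THF, 0 °C; t-BuMe2SiCl (1 equiv); diol in excess
Reagents that add atoms: tert-butyldimethylsilyl chloride, CC(C)(C)[Si](C)(C)Cl
Why: Statistical monosilylation of the symmetrical diol through its monosodium alkoxide.

Step 10
Reactants: 15 4-[(tert-butyldimethylsilyl)oxy]but-2-yn-1-ol
Product: 17 (2Z)-4-[(tert-butyldimethylsilyl)oxy]-3-iodobut-2-en-1-ol, via cyclic sodium alkenylaluminate 16 (not isolated)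
Conditions: NaAlH2(OCH2CH2OMe)2, THF, 0 °C; then I2, −78 → 0 °C
Reagents that add atoms: iodine, II
Why: Hydroxyl-directed trans-hydroalumination of the propargylic alcohol places aluminium on the distal alkyne carbon (C8) on the side of the CH2O group, and iodinolysis with retention gives the (Z)-3-iodo allylic alcohol, which fixes the C7=C8 geometry.

Step 11
Reactants: 17 (2Z)-4-[(tert-butyldimethylsilyl)oxy]-3-iodobut-2-en-1-ol; 18 5-bromo-2-methylpent-2-ene
Product: 20 (2E)-3-{[(tert-butyldimethylsilyl)oxy]methyl}-7-methylocta-2,6-dien-1-ol, via (4-methylpent-3-en-1-yl)zinc bromide 19 (not isolated)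
Conditions: 18, Zn dust, LiCl, THF, 50 °C; then 17, Pd(OAc)2 (2 mol %), SPhos (4 mol %), THF, 25 °C (zinc reagent 2.2 equiv)
Reagents that add atoms: none
Why: Negishi sp2–sp3 cross-coupling transfers the C9–C13 chain to the alkenyl iodide with retention of geometry, so C9 ends cis to C6; the zinc reagent is in excess because the free hydroxyl may consume part of it.

Step 12
Reactants: 20 (2E)-3-{[(tert-butyldimethylsilyl)oxy]methyl}-7-methylocta-2,6-dien-1-ol
Product: 21 (2E)-3-{[(tert-butyldimethylsilyl)oxy]methyl}-7-methylocta-2,6-dien-1-yl 2,2-dimethylpropanoate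
Conditions: t-BuCOCl, pyridine, DMAP (cat.), CH2Cl2, 0 °C
Reagents that add atoms: pivaloyl chloride, CC(C)(C)C(Cl)=O
Why: Acylation of the primary allylic alcohol; the pivalate tolerates the later carbanion step and deactivates the C7=C8 alkene for step 13.

Step 13
Reactants: 21 (2E)-3-{[(tert-butyldimethylsilyl)oxy]methyl}-7-methylocta-2,6-dien-1-yl 2,2-dimethylpropanoate
Product: 22 (2E,6E)-3-{[(tert-butyldimethylsilyl)oxy]methyl}-8-hydroxy-7-methylocta-2,6-dien-1-yl 2,2-dimethylpropanoate
Conditions: SeO2 (cat.), t-BuOOH, salicylic acid (cat.), CH2Cl2, 25 °C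
Reagents that add atoms: tert-butyl hydroperoxide, CC(C)(C)OO (oxygen passed on through selenium dioxide, O=[Se]=O)
Why: SeO2-catalysed allylic oxidation (ene reaction, then [2,3]-shift) should hydroxylate the E-methyl group of the terminal trisubstituted alkene, as with geranyl esters, because the C7=C8 alkene is deactivated by its two allylic oxygens.

Step 14
Reactants: 22 (2E,6E)-3-{[(tert-butyldimethylsilyl)oxy]methyl}-8-hydroxy-7-methylocta-2,6-dien-1-yl 2,2-dimethylpropanoate
Product: 23 (2E,6E)-8-bromo-3-{[(tert-butyldimethylsilyl)oxy]methyl}-7-methylocta-2,6-dien-1-yl 2,2-dimethylpropanoate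
Conditions: CBr4, PPh3, CH2Cl2, −20 → 0 °C
Reagents that add atoms: carbon tetrabromide, BrC(Br)(Br)Br
Why: Appel bromination of the primary allylic alcohol by SN2 on the alkoxyphosphonium ion, without allylic transposition.

Step 15
Reactants: 13 (2Z,5R)-2,10-dimethyl-6-methylidene-5-[(phenylsulfonyl)methyl]undeca-2,9-dien-1-ol; 23 (2E,6E)-8-bromo-3-{[(tert-butyldimethylsilyl)oxy]methyl}-7-methylocta-2,6-dien-1-yl 2,2-dimethylpropanoate
Product: 25 (2E,6E,10R,12Z)-3-{[(tert-butyldimethylsilyl)oxy]methyl}-14-hydroxy-7,13-dimethyl-10-(6-methylhepta-1,5-dien-2-yl)-9-(phenylsulfonyl)tetradeca-2,6,12-trien-1-yl 2,2-dimethylpropanoate (C9 epimers), via dilithio derivative 24 (not isolated)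
Conditions: 13, n-BuLi (2.05 equiv), THF, −78 °C; then 23, −78 → −40 °C
Reagents that add atoms: none
Why: The O,C-dianion of the hydroxy sulfone is alkylated at the sulfonyl carbanion, by far its more nucleophilic site, by the primary allylic bromide (SN2 sulfone alkylation), forming C13–C14 with the C11=C12 geometry retained.

Step 16
Reactants: 25 the C14 (chain C9) sulfone from step 15
Product: 26 (2E,6E,10R,12Z)-3-{[(tert-butyldimethylsilyl)oxy]methyl}-14-hydroxy-7,13-dimethyl-10-(6-methylhepta-1,5-dien-2-yl)tetradeca-2,6,12-trien-1-yl 2,2-dimethylpropanoate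
Conditions: Na/Hg (6 %), Na2HPO4, MeOH/THF, −20 °C
Reagents that add atoms: none
Why: Reductive desulfonylation by electron transfer from sodium amalgam (Julia conditions) replaces the C14 sulfonyl group by hydrogen; the buffered cold medium should leave pivalate, silyl ether and alkenes alone.

Step 17
Reactants: 26 the C5 alcohol / C6 pivalate from step 16
Product: 27 (2E,6E,10R,12Z)-3-{[(tert-butyldimethylsilyl)oxy]methyl}-7,13-dimethyl-10-(6-methylhepta-1,5-dien-2-yl)tetradeca-2,6,12-triene-1,14-diol
Conditions: i-Bu2AlH, CH2Cl2, −78 °C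
Reagents that add atoms: none
Why: Hydride cleavage of the pivalate ester frees the C6 alcohol without touching the silyl ether.

Step 18
Reactants: 27 the C5,C6 diol
Product: 28 (2E,6E,10R,12Z)-3-{[(tert-butyldimethylsilyl)oxy]methyl}-1,14-dichloro-7,13-dimethyl-10-(6-methylhepta-1,5-dien-2-yl)tetradeca-2,6,12-triene
Conditions: NCS, Me2S, CH2Cl2, −40 → 0 °C
Reagents that add atoms: N-chlorosuccinimide, ClN1C(=O)CCC1=O
Why: Corey–Kim chlorination: each primary allylic alcohol is activated as an alkoxysulfonium ion and displaced by chloride in an SN2 step, which keeps alkene position and geometry.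

Step 19
Reactants: 28 the bis(allylic chloride) silyl ether
Product: 29 (2E,6E,10R,12Z)-1,14-dichloro-3-(hydroxymethyl)-7,13-dimethyl-10-(6-methylhepta-1,5-dien-2-yl)tetradeca-2,6,12-triene (named on the tetradecatriene chain for continuity)
Conditions: HF·pyridine, pyridine, THF, 0 °C
Reagents that add atoms: none
Why: Fluoride-assisted cleavage of the primary silyl ether under weakly acidic, non-basic conditions that should not substitute the allylic chlorides.

Step 20
Reactants: 29 the bis(allylic chloride) with free C8 hydroxymethyl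
Product: 31 [(1E,5Z,8R,11E)-5,11-dimethyl-8-(6-methylhepta-1,5-dien-2-yl)cyclotetradeca-1,5,11-trien-1-yl]methanol (target), via lithium alkoxide 30 (not isolated)
Conditions: n-BuLi (1.0 equiv), THF (0.003 M), −78 °C; then activated zerovalent barium (1.1 equiv, from BaI2 + 2 LiC12H10 [lithium biphenylide], THF, 25 °C) added over 4 h, −78 °C; NH4Cl (aq)
Reagents that add atoms: none
Why: Proposed new method: zerovalent barium inserts into one C–Cl bond of 30 by two single-electron transfers to give a σ-allylbarium chloride that keeps its alkene geometry at −78 °C and then displaces the remaining primary allylic chloride by SN2 at carbon, forming C5–C6. The closest known reaction type is the intermolecular, α,α′-selective and geometry-retaining coupling of allylbarium reagents with allylic halides, run here inside one molecule as a reductive macrocyclisation; the nearest ring-forming analogy is the Ni(CO)4 cyclisation of bis(allylic bromides). The 14-membered ring closes in an exo-tet mode at a primary carbon (C5 or C6, whichever end was not metalated), and no stereocentre is formed, so C1 is untouched. The step needs head-to-head coupling, retention of the C3=C4 and C7=C8 geometries, a single metalation per molecule and survival of the C8 oxygen: the hindered γ-termini (C3 secondary, C8 fully substituted) and the cold barium counter-ion should secure the first two, adding the barium slowly to a dilute solution keeps chloride in excess so that each molecule is metalated once and cyclises before it meets more metal or another chain, and the lithium alkoxide removes the 1,4-elimination open to a C6-centred allylbarium because oxide is no leaving group.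

Compound list
1 | (S)-(+)-carvone | CC1=CC[C@@H](CC1=O)C(C)=C | starting material
2 | potassium dienolate of 1 (O–K at C1, C1=C6) | CC1=CC[C@@H](C=C1[O-])C(C)=C.[K+] | intermediate
3 | (5R)-6-hydroxy-2-methyl-5-(prop-1-en-2-yl)cyclohex-2-en-1-one (C6 epimer mixture) | CC1=CC[C@@H](C(O)C1=O)C(C)=C | intermediate
4 | methyl (2Z,5R)-5-formyl-2,6-dimethylhepta-2,6-dienoate | COC(=O)/C(C)=C\C[C@H](C(C)=C)C=O | intermediate
5 | methyl (2Z,5R)-5-(hydroxymethyl)-2,6-dimethylhepta-2,6-dienoate | COC(=O)/C(C)=C\C[C@H](C(C)=C)CO | intermediate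
6 | methyl (2Z,5R)-5-(iodomethyl)-2,6-dimethylhepta-2,6-dienoate | COC(=O)/C(C)=C\C[C@H](C(C)=C)CI | intermediate
7 | methyl (2Z,5R)-2,6-dimethyl-5-[(phenylsulfonyl)methyl]hepta-2,6-dienoate | COC(=O)/C(C)=C\C[C@H](C(C)=C)CS(=O)(=O)c1ccccc1 | intermediate
8 | methyl (2Z,5R)-6-(chloromethyl)-2-methyl-5-[(phenylsulfonyl)methyl]hepta-2,6-dienoate | COC(=O)/C(C)=C\C[C@H](C(=C)CCl)CS(=O)(=O)c1ccccc1 | intermediate
9 | prenyl bromide (1-bromo-3-methylbut-2-ene) | CC(C)=CCBr | starting material
10 | 3-methylbut-2-en-1-yl phenyl sulfone | CC(C)=CCS(=O)(=O)c1ccccc1 | intermediate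
11 | α-lithio derivative of 10 | [Li]C(C=C(C)C)S(=O)(=O)c1ccccc1 | intermediate
12 | methyl (2Z,5R)-2,10-dimethyl-6-methylidene-8-(phenylsulfonyl)-5-[(phenylsulfonyl)methyl]undeca-2,9-dienoate (C8 epimers) | COC(=O)/C(C)=C\C[C@H](C(=C)CC(C=C(C)C)S(=O)(=O)c1ccccc1)CS(=O)(=O)c1ccccc1 | intermediate
13 | (2Z,5R)-2,10-dimethyl-6-methylidene-5-[(phenylsulfonyl)methyl]undeca-2,9-dien-1-ol | OC/C(C)=C\C[C@H](C(=C)CCC=C(C)C)CS(=O)(=O)c1ccccc1 | intermediate
14 | but-2-yne-1,4-diol | OCC#CCO | starting material
15 | 4-[(tert-butyldimethylsilyl)oxy]but-2-yn-1-ol | OCC#CCO[Si](C)(C)C(C)(C)C | intermediate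
16 | cyclic sodium alkenylaluminate from 15 (Al on C3, O–Al ring) | [Na+].COCCO[Al-]1(OCCOC)OCC=C1CO[Si](C)(C)C(C)(C)C | intermediate
17 | (2Z)-4-[(tert-butyldimethylsilyl)oxy]-3-iodobut-2-en-1-ol | OC/C=C(\I)CO[Si](C)(C)C(C)(C)C | intermediate
18 | 5-bromo-2-methylpent-2-ene | CC(C)=CCCBr | starting material
19 | (4-methylpent-3-en-1-yl)zinc bromide | CC(C)=CCC[Zn]Br | intermediate
20 | (2E)-3-{[(tert-butyldimethylsilyl)oxy]methyl}-7-methylocta-2,6-dien-1-ol | OC/C=C(\CCC=C(C)C)CO[Si](C)(C)C(C)(C)C | intermediate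
21 | (2E)-3-{[(tert-butyldimethylsilyl)oxy]methyl}-7-methylocta-2,6-dien-1-yl 2,2-dimethylpropanoate | CC(C)(C)C(=O)OC/C=C(\CCC=C(C)C)CO[Si](C)(C)C(C)(C)C | intermediate
22 | (2E,6E)-3-{[(tert-butyldimethylsilyl)oxy]methyl}-8-hydroxy-7-methylocta-2,6-dien-1-yl 2,2-dimethylpropanoate | CC(C)(C)C(=O)OC/C=C(\CC/C=C(\C)CO)CO[Si](C)(C)C(C)(C)C | intermediate
23 | (2E,6E)-8-bromo-3-{[(tert-butyldimethylsilyl)oxy]methyl}-7-methylocta-2,6-dien-1-yl 2,2-dimethylpropanoate | CC(C)(C)C(=O)OC/C=C(\CC/C=C(\C)CBr)CO[Si](C)(C)C(C)(C)C | intermediate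
24 | O,C-dilithio derivative of 13 (Li on the C5 oxygen and on C14) | [Li]OC/C(C)=C\C[C@H](C(=C)CCC=C(C)C)C([Li])S(=O)(=O)c1ccccc1 | intermediate
25 | (2E,6E,10R,12Z)-3-{[(tert-butyldimethylsilyl)oxy]methyl}-14-hydroxy-7,13-dimethyl-10-(6-methylhepta-1,5-dien-2-yl)-9-(phenylsulfonyl)tetradeca-2,6,12-trien-1-yl 2,2-dimethylpropanoate (C9 epimers) | OC/C(C)=C\C[C@H](C(=C)CCC=C(C)C)C(C/C(C)=C/CC/C(CO[Si](C)(C)C(C)(C)C)=C\COC(=O)C(C)(C)C)S(=O)(=O)c1ccccc1 | intermediate
26 | (2E,6E,10R,12Z)-3-{[(tert-butyldimethylsilyl)oxy]methyl}-14-hydroxy-7,13-dimethyl-10-(6-methylhepta-1,5-dien-2-yl)tetradeca-2,6,12-trien-1-yl 2,2-dimethylpropanoate | OC/C(C)=C\C[C@H](C(=C)CCC=C(C)C)CC/C(C)=C/CC/C(CO[Si](C)(C)C(C)(C)C)=C\COC(=O)C(C)(C)C | intermediate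
27 | (2E,6E,10R,12Z)-3-{[(tert-butyldimethylsilyl)oxy]methyl}-7,13-dimethyl-10-(6-methylhepta-1,5-dien-2-yl)tetradeca-2,6,12-triene-1,14-diol | OC/C(C)=C\C[C@H](C(=C)CCC=C(C)C)CC/C(C)=C/CC/C(CO[Si](C)(C)C(C)(C)C)=C\CO | intermediate
28 | (2E,6E,10R,12Z)-3-{[(tert-butyldimethylsilyl)oxy]methyl}-1,14-dichloro-7,13-dimethyl-10-(6-methylhepta-1,5-dien-2-yl)tetradeca-2,6,12-triene | ClC/C(C)=C\C[C@H](C(=C)CCC=C(C)C)CC/C(C)=C/CC/C(CO[Si](C)(C)C(C)(C)C)=C\CCl | intermediate
29 | (2E,6E,10R,12Z)-1,14-dichloro-3-(hydroxymethyl)-7,13-dimethyl-10-(6-methylhepta-1,5-dien-2-yl)tetradeca-2,6,12-triene | ClC/C(C)=C\C[C@H](C(=C)CCC=C(C)C)CC/C(C)=C/CC/C(CO)=C\CCl | intermediate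
30 | lithium alkoxide of 29 | ClC/C(C)=C\C[C@H](C(=C)CCC=C(C)C)CC/C(C)=C/CC/C(C[O-])=C\CCl.[Li+] | intermediate
31 | [(1E,5Z,8R,11E)-5,11-dimethyl-8-(6-methylhepta-1,5-dien-2-yl)cyclotetradeca-1,5,11-trien-1-yl]methanol | C=C(CCC=C(C)C)[C@H]1C/C=C(/C)CC/C=C(/CO)CC/C=C(\C)CC1 | target

Total step count: 20. Longest linear sequence: 13 steps (steps 1–5, 7, 8, 15–20, from (S)-carvone); the other branch (steps 9–14, then 15–20) has 12.

Steps most likely to fail

1. Step 20 (proposed new method). The remaining chloride may be metalated before the ring closes, chains may couple with each other and oligomerise, the allylbarium may attack through its γ-terminus, or a 1,3-metal shift may erode the alkene geometry. Fallback by known chemistry, setting out from 26 and returning at 31: the C6 pivalate of 26 is replaced by a sulfonyl group through palladium-catalysed allylic substitution (Pd(PPh3)4, PhSO2Na, THF/MeOH, 50 °C) to give the C6 allylic phenyl sulfone with free C5 alcohol F1; NCS/Me2S converts the C5 alcohol into the allylic chloride F2; slow addition of F2 to LiN(SiMe3)2 in THF at high dilution closes the 14-membered ring by intramolecular alkylation of the C6 sulfonyl carbanion by the C5 chloride and gives the cyclic C6 sulfone F3; PdCl2(dppp)/LiBHEt3 removes the sulfonyl group with hydride delivery to the less substituted allyl terminus C6 and gives the tert-butyldimethylsilyl ether of the target F4; Bu4NF then gives 31.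

2. Step 7. The sulfonyl carbanion may add to the enoate in a conjugate sense or attack the ester, in competition with allylic substitution, and reversible addition may isomerise the Z-enoate. Fallback, setting out from 8 and returning at 13: the enoate is taken out before the carbanion is introduced. i-Bu2AlH (CH2Cl2, −78 °C) reduces the ester of 8 to the allylic alcohol chloride F5; F5 is alkylated with 2.2 equiv of lithiated 10 (the first equivalent takes the hydroxyl proton) to give the hydroxy bis-sulfone F6; PdCl2(dppp)/LiBHEt3 then removes only the allylic sulfonyl group and gives 13.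

3. Step 13. The oxidation may stop early, run on to the enal, or attack the allylic positions of the C7=C8 alkene. Fallback, setting out from 17 and returning at 22: C9–C11 are brought in as a masked aldehyde and the E-alkene is built by a stabilised Wittig reaction. (3,3-Dimethoxypropyl)zinc bromide F7, made from 3-bromo-1,1-dimethoxypropane with Zn/LiCl, is coupled with 17 (Pd(OAc)2, SPhos, THF) to give the acetal alcohol F8; pivaloylation gives the acetal pivalate F9; LiBF4 in wet MeCN frees the aldehyde F10; Ph3P=C(CH3)CHO (toluene, 80 °C) gives the (E)-2-methyl enal F11; NaBH4/CeCl3·7H2O (MeOH, 0 °C) gives 22.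

Further compounds
F1 | step 20 | 26 with the C6 pivalate replaced by phenylsulfonyl, C5 alcohol free | OC/C(C)=C\C[C@H](C(=C)CCC=C(C)C)CC/C(C)=C/CC/C(CO[Si](C)(C)C(C)(C)C)=C\CS(=O)(=O)c1ccccc1
F2 | step 20 | F1 with the C5 alcohol replaced by chloride | ClC/C(C)=C\C[C@H](C(=C)CCC=C(C)C)CC/C(C)=C/CC/C(CO[Si](C)(C)C(C)(C)C)=C\CS(=O)(=O)c1ccccc1
F3 | step 20 | tert-butyldimethylsilyl ether of the target carrying phenylsulfonyl at C6 (epimers) | C=C(CCC=C(C)C)[C@H]1C/C=C(/C)CC(S(=O)(=O)c2ccccc2)/C=C(/CO[Si](C)(C)C(C)(C)C)CC/C=C(\C)CC1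
F4 | step 20 | tert-butyldimethylsilyl ether of the target | C=C(CCC=C(C)C)[C@H]1C/C=C(/C)CC/C=C(/CO[Si](C)(C)C(C)(C)C)CC/C=C(\C)CC1
F5 | step 7 | (2Z,5R)-6-(chloromethyl)-2-methyl-5-[(phenylsulfonyl)methyl]hepta-2,6-dien-1-ol | OC/C(C)=C\C[C@H](C(=C)CCl)CS(=O)(=O)c1ccccc1
F6 | step 7 | (2Z,5R)-2,10-dimethyl-6-methylidene-8-(phenylsulfonyl)-5-[(phenylsulfonyl)methyl]undeca-2,9-dien-1-ol (C8 epimers) | OC/C(C)=C\C[C@H](C(=C)CC(C=C(C)C)S(=O)(=O)c1ccccc1)CS(=O)(=O)c1ccccc1
F7 | step 13 | (3,3-dimethoxypropyl)zinc bromide | COC(CC[Zn]Br)OC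
F8 | step 13 | (2E)-3-{[(tert-butyldimethylsilyl)oxy]methyl}-6,6-dimethoxyhex-2-en-1-ol | OC/C=C(\CCC(OC)OC)CO[Si](C)(C)C(C)(C)C
F9 | step 13 | (2E)-3-{[(tert-butyldimethylsilyl)oxy]methyl}-6,6-dimethoxyhex-2-en-1-yl 2,2-dimethylpropanoate | CC(C)(C)C(=O)OC/C=C(\CCC(OC)OC)CO[Si](C)(C)C(C)(C)C
F10 | step 13 | (2E)-3-{[(tert-butyldimethylsilyl)oxy]methyl}-6-oxohex-2-en-1-yl 2,2-dimethylpropanoate | CC(C)(C)C(=O)OC/C=C(\CCC=O)CO[Si](C)(C)C(C)(C)C
F11 | step 13 | (2E,6E)-3-{[(tert-butyldimethylsilyl)oxy]methyl}-7-methyl-8-oxoocta-2,6-dien-1-yl 2,2-dimethylpropanoate | CC(C)(C)C(=O)OC/C=C(\CC/C=C(\C)C=O)CO[Si](C)(C)C(C)(C)C
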